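A small charge of substrate, 0.200 M, meets far more reagent, 2.00 M, in the alder run. Substrate is therefore the limiting reagent, and by the overall equation full turnover takes 10.0% of that reagent, so I hold c(reagent) constant in alder (pseudo-first-order).

| flask | substrate | reagent | time |
|---|---|---|---|
| larch | 0.600 M | 0.660 M |  |
| cedar | 0.600 M | 1.30 M |  |
| birch | 0.900 M | 0.660 M |  |
| alder | 0.200 M | 2.00 M | 50 min |

- larch run (time / min: [target] / M): 1.8: 0.0048; 5.4: 0.0145; 10: 0.0374; 16: 0.0679; 24: 0.1001; 32: 0.1144; 40: 0.1294; 50: 0.1356
- cedar run (time / min: [target] / M): 1.8: 0.0041; 5.4: 0.0267; 10: 0.0647; 16: 0.1142; 24: 0.1570; 32: 0.1771; 40: 0.1938; 50: 0.1912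
- birch run (time / min: [target] / M): 1.8: 0.0043; 5.4: 0.0192; 10: 0.0533; 16: 0.0915; 24: 0.1278; 32: 0.1593; 40: 0.1760; 50: 0.1840

(standard deviation of a reading: 0.002 M)

* how the opening rate goes with [substrate] round the charge of the larch run: the exponent of the rate at two percent of substrate gone to target (one fixed amount of target, the same in the runs compared)
* how the opening rate goes with [reagent] round the charge of the larch run: the exponent of the rate at two percent of substrate gone to target
* target in the alder run at 50 min, as a share of the substrate charged

- Overall: substrate + reagent -> target.
- Constant volume, constant temperature.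
- An order is taken over about fifteen percent of the charge, up and down.

1. The opening. The larch run averages 0.002667 M min⁻¹ up to 1.8 min, but 0.005083 M min⁻¹ between 10 min and 16 min, faster than at the start. I read this lag as an unseen form between substrate and target, one that reagent may turn to target or that may go astray.

2. The rule. I take the share at 50 min as a ceiling times c(reagent)/(c(reagent) + half-mark). From larch to cedar the reading rises by a factor 1.41, which gives 0.952 M. This is the half-mark, the c(reagent) at which the share stands at half of its ceiling for a fixed c(substrate). It is a reading and carries their scatter.

3. The ceiling. Larch gives 55.2% and birch 49.9%, lower with more substrate. A straight line through both reaches 62.2% at the alder charge.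

4. The alder curve. I expect a level of 42.2%, or 0.0844 M of target. At 16 min larch stands at half of its last reading and birch at half, both with 0.660 M of reagent. Cedar, with 1.30 M, already stands at 59.7% of its last reading there, more than larch, so I place the knee of alder, with 2.00 M, before 16 min.

5. The order. If the opening rate carries the same factor, its exponent in reagent round larch is half-mark/(c(reagent) + half-mark), 0.591.

The forecast gives 0.8, 0.9 and 45%, higher than my exponent and share, reasoning “so it nearly gets there by 50 min”.

    substrate → intermediate (0.1164 min⁻¹)
    intermediate + reagent → target (0.03288 L mol⁻¹ min⁻¹)
    intermediate → side product (0.03420 min⁻¹)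
    target + reagent → side product (0.006960 L mol⁻¹ min⁻¹)
    2 substrate → homo dimer (0.04680 L mol⁻¹ min⁻¹)

The flask gives 0.62 in substrate, 0.66 in reagent and 38.3% in alder. Where two percent of the larch substrate has turned, the cedar rate stands 1.5 times the larch rate, for 1.97 times the reagent. At the alder charge the half-mark factor is 67.8%, so 38.3% corresponds to a ceiling of 56.6%, lower than my 62.2% and beside the 55.2% of larch.

All runs were generated by integration on assumed constants; noise was put on by code.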